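## Analysis of the target

The target is the 2‑hydroxybenzoate of a daucane‑type diol. Ring A is a cyclopentane (C1, C2, C3, C4, C5) and ring B a cycloheptene (C1, C5, C6, C7, C8, C9, C10) fused along C1–C5; C1 carries the angular methyl, C4 a hydroxyl and an isopropyl group, C6 the ester oxygen, and C8 a methyl on the C8=C9 double bond. There are four contiguous stereocentres. With β defined as the face of ring A that carries the isopropyl group, the C1 methyl and the C4 hydroxyl are α and H5 and the C6 oxygen are β, so the rings are trans‑fused; in this numbering the descriptors are 1R,4R,5S,6S. The sensitive points are the tertiary C4 hydroxyl (β to C6, so a C6 ketone can dehydrate or open ring A by retro‑aldol cleavage), the C8=C9 alkene (β,γ to C6, so it can move into conjugation with a C6 ketone) and the phenolic ester. The synthesis is hard because the quaternary C1 sits next to the doubly flanked C5 in a seven‑membered ring, and because the ring B carbon on C1 (C10) is anti to the C4 oxygen, so no hydroxyl‑directed delivery can place it. The strategy rests on one feature: C8=C9 is γ,δ to C5, and C5 is α to the oxygenated C6. Ring B can therefore arise when a radical at C8 cuts a C5–C9 bond, and that bond can belong to a cyclobutane (C1, C5, C9, C10) laid across C1–C5 by a (2+2) photocycloaddition of a ring A enone (C6 carbonyl, C1=C5) with a vinyl group (C9=C10) tethered through C7 and C8.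

## Retrosynthetic reasoning

**Ester C6–O.** The acyl–oxygen bond is cut last: 18 comes from diol 15 and acid chloride 16 by way of acetate 17. The cut is placed here because the phenolic ester tolerates neither hydride nor radical steps, and because the secondary C6 hydroxyl of 15 is easily told apart from the buried tertiary C4 hydroxyl. The phenol travels as its acetate so that the acid chloride cannot oligomerise.

**C6–H.** Diol 15 is traced to β‑hydroxy ketone 14. The C4 hydroxyl is α and C6 hangs from the α side of C5, so a borohydride bound to the C4 oxygen can only reach the α face of the carbonyl, which gives the β C6 oxygen. This requires the free C4 hydroxyl, so 14 is taken back to its triethylsilyl ether 13 only one step earlier.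

**C5–C9 (retro‑fragmentation).** In 13 the C8=C9 alkene and the C5–H bond are the two ends of a broken bond. Reconnecting C5 to C9 and placing a radical leaving group on C8 gives oxalate 12 and its alcohol 11. Two cyclobutane bonds could break in the forward step, and the radical lies in the five‑membered ring that also holds C5–C9, so the exocyclic C9–C10 bond overlaps better with it. The step is therefore run with slow addition of the hydride: C9–C10 opening, which leads to a primary radical and is close to thermoneutral, can then revert, while C5–C9 opening gives a tertiary α‑keto radical and releases all the strain. The hydrogen atom that ends the chain sets C5.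

**C5–C9 and C1–C10 (key disconnection).** Photoadduct 11 is cut across the cyclobutane to enone 10. These two bonds are chosen because they create the quaternary C1 and bring in all the carbon atoms of ring B in one step, from a substrate whose two alkenes are three atoms apart so that the regiochemistry is fixed by the tether. The forward reaction has to deliver the vinyl group to the β face, syn to the isopropyl group and anti to the silyloxy group on C4.

**C7–C8.** Aldol 10 is cut between C7 and C8 into methyl ketone 7 and methyl vinyl ketone 8. This is the shortest way to a tertiary carbinol that serves first as part of the tether and then as the radical precursor. The stereocentre at C8 is not controlled, which is acceptable because C8 becomes trigonal again in the fragmentation.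

**C6–C7.** Ketone 7 is taken back through carbinol 6 to aldehyde 5 by removing the methyl group from C6; methyl addition and oxidation are needed in the forward direction.

**Ring A.** Aldehyde 5 is the aldol condensation product of keto aldehyde 4, which is the ozonolysis product of silyl ether 2 of (S)‑terpinen‑4‑ol 1. The ring contraction delivers the 1‑acyl‑2‑methylcyclopentene with the C4 carbinol and its isopropyl group already in place and in the right absolute configuration, so no stereocentre of ring A has to be made.

## Alternatives that were turned down

**Alternative 1:** Ring B is closed first and the angular methyl is added last. The disconnection removes the C1 methyl carbon (C15) from the skeleton: the tetrasubstituted C1=C5 alkene of dienediol A2 is cyclopropanated with Et2Zn and CH2I2 syn to the C4 hydroxyl to give cyclopropane A1 (C1–C15 and C5–C15), and the C5–C15 bond is later cleaved reductively.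
- For: the methyl group is α, on the side of the C4 hydroxyl, so the face is chosen by delivery from zinc bound to that hydroxyl. On this point the alternative is stronger than the chosen route, which has to rely on shielding by a silyl ether.
- Against: A2 already contains the whole hydroazulene, so ring B must be built by separate steps before the key step. The homoallylic C8=C9 alkene competes for the carbenoid, tetrasubstituted alkenes react slowly, and the reductive opening (after oxidation at C6) must choose C5–C15 over C5–C1 and then still set C5 by protonation.
- Comparison: the chosen route offers instead one step that makes ring B and C1 together from two simple pieces, and a shorter sequence.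

**Alternative 2:** The C6–C7 bond of ring B is disconnected. In the forward step the aldehyde C–H of 4,6‑dienal A4 adds across the diene under [Rh(dppe)]ClO4 and gives the β,γ‑unsaturated cycloheptenone A3, which is the same ketone as 13.
- For: the ring closure is catalytic and atom‑economic, needs no tin, has no counterpart of the cyclobutane regiochemistry question, and places the alkene directly at C8=C9. On these points it is as strong as or stronger than the chosen fragmentation.
- Against: A4 needs the quaternary C1 with a dienyl group trans to the formyl group on C5. That centre would have to come from an intermolecular conjugate addition to a hindered β,β‑disubstituted enal such as 5, with the same face problem relative to C4 and without a tether to help. The aldehyde lies between two fully substituted carbons, which invites decarbonylation at rhodium, and the α‑stereocentre C5 can epimerise.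
- Comparison: the chosen route moves the making of C1 into the intramolecular step and pays for it with the fragmentation.

**Alternative 3:** The C1–C5 and C9–C10 bonds are disconnected. Acetoxypyranone A6 gives the 3‑oxidopyrylium ylide with Et3N, which adds across the tethered 1,1‑disubstituted alkene and forms oxygen‑bridged hydroazulenone A5, closing rings A and B at once.
- For: the cycloaddition is thermal, its regiochemistry is fixed by the tether, and it builds both rings and C1 in one step, so it is at least as convergent as the photocycloaddition.
- Against: C5 emerges bearing the bridging oxygen and the alkene emerges as the conjugated C7=C8 enone with oxygen on C9. The bridge must therefore be excised reductively, C5 set by protonation, the C9 oxygen removed and the alkene moved to C8=C9, which costs several redox steps. The C4 carbinol also has to be made enantioselectively in a furan precursor instead of being bought.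
- Comparison: the chosen route leaves no extra oxygen behind, because the bond that is cut is the one that creates the C8=C9 alkene and the C5–H bond.

Key step: step 7

Assumption: commercial (S)‑terpinen‑4‑ol is taken as enantiomerically pure, and the aldol of step 6 is taken to give both C8 epimers, which are separated; the (8R) epimer is drawn, and the (8S) epimer can be carried through the same steps because C8 becomes trigonal in step 9.

## Route

Step 1
Reactants: 1 (S)‑terpinen‑4‑ol [(1S)‑4‑methyl‑1‑(propan‑2‑yl)cyclohex‑3‑en‑1‑ol]
Product: 2 triethyl{[(1S)‑4‑methyl‑1‑(propan‑2‑yl)cyclohex‑3‑en‑1‑yl]oxy}silane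
Conditions: TESOTf, 2,6‑lutidine, CH2Cl2, 0 °C to rt
Reagents that add atoms: triethylsilyl trifluoromethanesulfonate, CC[Si](CC)(CC)OS(=O)(=O)C(F)(F)F
Why: Silylation of a hindered tertiary alcohol with a silyl triflate and a non‑nucleophilic base; the ether protects the future β‑oxygenated carbonyl compounds and later supplies the bulk on the α face of C4. The triethylsilyl group is chosen because it must come off at the end next to a ketone. The stereocentre is not touched.

Step 2
Reactants: 2 triethylsilyl ether of (S)‑terpinen‑4‑ol
Product: 4 (3S)‑6‑oxo‑3‑(propan‑2‑yl)‑3‑[(triethylsilyl)oxy]heptanal, via ozonide 3 (not isolated)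
Conditions: O3, CH2Cl2, −78 °C; then PPh3, −78 °C to rt
Reagents that add atoms: ozone, [O-][O+]=O
Why: Ozonolysis of the only alkene, with reduction of the ozonide by the phosphine, gives the methyl ketone and the aldehyde; the silyl ether and the C4 stereocentre are inert.

Step 3
Reactants: 4 (3S)‑6‑oxo‑3‑(propan‑2‑yl)‑3‑[(triethylsilyl)oxy]heptanal
Product: 5 (5R)‑2‑methyl‑5‑(propan‑2‑yl)‑5‑[(triethylsilyl)oxy]cyclopent‑1‑ene‑1‑carbaldehyde
Conditions: Bn2NH·CF3CO2H, PhMe, 50 °C
Reagents that add atoms: none
Why: Amine‑salt‑mediated intramolecular aldol condensation. The aldehyde forms the enamine far faster than the ketone, attacks the methyl ketone in a 5‑(enolexo)‑exo‑trig closure, and the tertiary aldol loses water to the tetrasubstituted enal; the weakly acidic medium leaves the β‑silyloxy group in place. C4 is unchanged (its descriptor changes only because the priorities change).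

Step 4
Reactants: 5 (5R)‑2‑methyl‑5‑(propan‑2‑yl)‑5‑[(triethylsilyl)oxy]cyclopent‑1‑ene‑1‑carbaldehyde
Product: 6 1‑[(5R)‑2‑methyl‑5‑(propan‑2‑yl)‑5‑[(triethylsilyl)oxy]cyclopent‑1‑en‑1‑yl]ethan‑1‑ol (both carbinol epimers)
Conditions: MeMgBr, THF, −78 to 0 °C
Reagents that add atoms: methylmagnesium bromide, C[Mg]Br
Why: 1,2‑Grignard addition to the enal; conjugate addition is blocked by the fully substituted β‑carbon. The new carbinol centre is removed in step 5, so its configuration does not matter.

Step 5
Reactants: 6 allylic alcohol (both carbinol epimers)
Product: 7 1‑[(5R)‑2‑methyl‑5‑(propan‑2‑yl)‑5‑[(triethylsilyl)oxy]cyclopent‑1‑en‑1‑yl]ethan‑1‑one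
Conditions: Dess–Martin periodinane, NaHCO3, CH2Cl2, 0 °C to rt
Reagents that add atoms: none
Why: Buffered Dess–Martin oxidation of a secondary allylic alcohol to the enone; the buffer protects the silyl ether from the acetic acid that is released.

Step 6
Reactants: 7 1‑[(5R)‑2‑methyl‑5‑(propan‑2‑yl)‑5‑[(triethylsilyl)oxy]cyclopent‑1‑en‑1‑yl]ethan‑1‑one; 8 methyl vinyl ketone (but‑3‑en‑2‑one)
Product: 10 (3R)‑3‑hydroxy‑3‑methyl‑1‑[(5R)‑2‑methyl‑5‑(propan‑2‑yl)‑5‑[(triethylsilyl)oxy]cyclopent‑1‑en‑1‑yl]pent‑4‑en‑1‑one (4R,8R in target numbering), via lithium enolate 9 (not isolated)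
Conditions: LiN(iPr)2, THF, −78 °C; then 8, −78 °C; AcOH quench at −78 °C
Reagents that add atoms: lithium diisopropylamide, [Li]N(C(C)C)C(C)C (supplies the lithium of 9)
Why: Kinetic deprotonation of the enone at the acetyl methyl gives the cross‑conjugated lithium enolate, which adds 1,2 to the carbonyl of 8 under kinetic control at low temperature (aldol addition); the cold acidic quench prevents reversal and conjugate addition. C8 is formed without control; the epimers are separated and the (8R) epimer is taken on.

Step 7
Reactants: 10 (4R,8R) enone with the 3‑hydroxy‑3‑methylpent‑4‑enoyl chain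
Product: 11 tricyclic hydroxy ketone (target numbering, 1R,4R,5R,8R,9R): ring A carries on its β face a cis‑fused cyclobutane (C1, C5, C9, C10); C5 and C9 also belong to a cyclopentanone (C5, C6 carbonyl, C7, C8, C9); C8 bears the hydroxyl on the convex side and the methyl toward the cyclobutane; C4 bears the isopropyl (β) and triethylsilyloxy (α) groups
Conditions: hν (350 nm, Pyrex), degassed hexane (0.005 M), 0 °C
Reagents that add atoms: none
Why: Excitation and intersystem crossing give the triplet enone, which cannot relax by twisting because C1=C5 lies in a five‑membered ring. It bonds C5 to the internal vinyl carbon C9 first, a 5‑exo‑trig closure that forms the cyclopentanone ring and a 1,4‑biradical at C1 and C10; after spin inversion the biradical closes the four‑membered ring by C1–C10 bonding. The closest known reaction type is the intramolecular enone–alkene (2+2) photocycloaddition of hepta‑1,6‑dien‑3‑ones and 1‑acylcycloalkenes to bicyclo[3.2.0]heptan‑2‑ones (straight adducts, rule of five). C5 is set by the face of attack: the silyloxy group on the α face of C4, whose silicon is expected to prefer the rotamer anti to the isopropyl group and so to lie under ring A, should steer C9 to the β face, syn to the isopropyl group whose methine hydrogen can turn inward. C9 follows from the cis fusion of the four‑ and five‑membered rings, the only fusion possible, and C1 from the cis fusion of the cyclobutane onto ring A, since C10 can reach C1 only on the face where C9 sits. With the (8R) configuration the smaller hydroxyl, not the methyl, ends up next to C4 in the β‑face adduct, so C8 should reinforce C4. The step needs straight over crossed regiochemistry, secured by the three‑atom spacing of the alkenes, and β‑face selectivity, secured by the C4 silyl ether.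

Step 8
Reactants: 11 tricyclic hydroxy ketone
Product: 12 methyl oxalate of 11 at the C8 oxygen (1R,4R,5R,8R,9R)
Conditions: ClCOCO2Me, DMAP, pyridine, CH2Cl2, 0 °C
Reagents that add atoms: methyl chlorooxoacetate, COC(=O)C(Cl)=O
Why: Acylation of the only free hydroxyl with a small, very reactive acid chloride under nucleophilic catalysis gives the mixed oxalate, a radical precursor for tertiary alcohols; low temperature and prompt use limit elimination of the β‑acyloxy ketone.

Step 9
Reactants: 12 methyl oxalate of 11
Product: 13 (1R,4R,5R)‑1,8‑dimethyl‑4‑(propan‑2‑yl)‑4‑[(triethylsilyl)oxy] trans‑fused hydroazulen‑6‑one with the C8=C9 alkene [(3R,3aR,8aR)‑6,8a‑dimethyl‑3‑(propan‑2‑yl)‑3‑[(triethylsilyl)oxy]‑2,3,3a,5,8,8a‑hexahydroazulen‑4(1H)‑one]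
Conditions: Bu3SnH (slow addition), AIBN, PhMe, 110 °C
Reagents that add atoms: none
Why: Tin‑hydride deoxygenation of a tertiary methyl oxalate gives the C8 radical, and cyclobutylcarbinyl radical fragmentation of a photoadduct with ring expansion toward a carbonyl‑stabilised radical is the known reaction type; C5–C9 cleavage gives a tertiary α‑keto radical and releases all the ring strain, and slow addition lets the near‑thermoneutral C9–C10 opening revert. C5 is set by hydrogen transfer from the stannane to the β face, because the α face carries the C4 silyloxy group and the C1 methyl; the trans‑fused ketone should also be the more stable epimer since C6 then avoids the isopropyl group.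

Step 10
Reactants: 13 silyl ether of the hydroazulenone
Product: 14 (3R,3aR,8aR)‑3‑hydroxy‑6,8a‑dimethyl‑3‑(propan‑2‑yl)‑2,3,3a,5,8,8a‑hexahydroazulen‑4(1H)‑one
Conditions: HF·pyridine, pyridine, THF, 0 °C
Reagents that add atoms: none
Why: Fluoride‑driven cleavage of the triethylsilyl ether in a buffered, non‑basic medium; no alkoxide is formed, so retro‑aldol opening of ring A is avoided, and the medium is too mild to dehydrate the carbinol or to conjugate the β,γ‑alkene.

Step 11
Reactants: 14 β‑hydroxy ketone
Product: 15 (3R,3aS,4S,8aR)‑6,8a‑dimethyl‑3‑(propan‑2‑yl)‑1,2,3,3a,4,5,8,8a‑octahydroazulene‑3,4‑diol (1R,4R,5S,6S in target numbering)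
Conditions: Me4NBH(OAc)3, AcOH/MeCN, −20 °C
Reagents that add atoms: none
Why: Hydroxyl‑directed reduction (Evans–Saksena): the C4 hydroxyl exchanges onto boron and hydride is delivered intramolecularly. In the trans‑fused skeleton the α‑oriented C4 oxygen can lean only toward the α face of the C6 carbonyl, so H6 becomes α and the C6 oxygen β; the reagent does not reduce the ketone without this delivery.

Step 12
Reactants: 15 diol; 16 2‑(acetyloxy)benzoyl chloride
Product: 17 (3R,3aS,4S,8aR)‑3‑hydroxy‑6,8a‑dimethyl‑3‑(propan‑2‑yl)‑1,2,3,3a,4,5,8,8a‑octahydroazulen‑4‑yl 2‑(acetyloxy)benzoate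
Conditions: DMAP, pyridine, CH2Cl2, 0 °C to rt
Reagents that add atoms: none
Why: Nucleophile‑catalysed acylation of the secondary C6 hydroxyl; the tertiary C4 hydroxyl, flanked by the isopropyl group and C5, does not react, and the phenol is masked so that the acid chloride cannot self‑condense.

Step 13
Reactants: 17 acetylsalicylate
Product: 18 (3R,3aS,4S,8aR)‑3‑hydroxy‑6,8a‑dimethyl‑3‑(propan‑2‑yl)‑1,2,3,3a,4,5,8,8a‑octahydroazulen‑4‑yl 2‑hydroxybenzoate (the target)
Conditions: pyrrolidine, CH2Cl2, 0 °C
Reagents that add atoms: none
Why: Aminolysis of the aryl acetate, an activated ester, is much faster than attack on the hindered secondary benzoate, so only the phenol is set free.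

## Compound list

1 | (S)‑terpinen‑4‑ol | CC1=CC[C@](O)(C(C)C)CC1 | starting material
2 | triethylsilyl ether of 1 | CC1=CC[C@](O[Si](CC)(CC)CC)(C(C)C)CC1 | intermediate
3 | ozonide of 2 (mixture at the two trioxolane carbons) | CC12OOC(O1)C[C@](O[Si](CC)(CC)CC)(C(C)C)CC2 | intermediate (not isolated)
4 | (3S)‑6‑oxo‑3‑(propan‑2‑yl)‑3‑[(triethylsilyl)oxy]heptanal | CC(=O)CC[C@@](O[Si](CC)(CC)CC)(C(C)C)CC=O | intermediate
5 | (5R)‑2‑methyl‑5‑(propan‑2‑yl)‑5‑[(triethylsilyl)oxy]cyclopent‑1‑ene‑1‑carbaldehyde | O=CC1=C(C)CC[C@@]1(O[Si](CC)(CC)CC)C(C)C | intermediate
6 | 1‑[(5R)‑2‑methyl‑5‑(propan‑2‑yl)‑5‑[(triethylsilyl)oxy]cyclopent‑1‑en‑1‑yl]ethan‑1‑ol (both carbinol epimers) | CC(O)C1=C(C)CC[C@@]1(O[Si](CC)(CC)CC)C(C)C | intermediate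
7 | 1‑[(5R)‑2‑methyl‑5‑(propan‑2‑yl)‑5‑[(triethylsilyl)oxy]cyclopent‑1‑en‑1‑yl]ethan‑1‑one | CC(=O)C1=C(C)CC[C@@]1(O[Si](CC)(CC)CC)C(C)C | intermediate
8 | methyl vinyl ketone | CC(=O)C=C | starting material
9 | lithium enolate of 7 | [Li]OC(=C)C1=C(C)CC[C@@]1(O[Si](CC)(CC)CC)C(C)C | intermediate (not isolated)
10 | (3R)‑3‑hydroxy‑3‑methyl‑1‑[(5R)‑2‑methyl‑5‑(propan‑2‑yl)‑5‑[(triethylsilyl)oxy]cyclopent‑1‑en‑1‑yl]pent‑4‑en‑1‑one | C=C[C@](C)(O)CC(=O)C1=C(C)CC[C@@]1(O[Si](CC)(CC)CC)C(C)C | intermediate
11 | tricyclic cyclobutane photoadduct (1R,4R,5R,8R,9R) | C[C@@]1(O)CC(=O)[C@]23[C@H]1C[C@@]2(C)CC[C@@]3(O[Si](CC)(CC)CC)C(C)C | intermediate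
12 | methyl oxalate of 11 | C[C@@]1(OC(=O)C(=O)OC)CC(=O)[C@]23[C@H]1C[C@@]2(C)CC[C@@]3(O[Si](CC)(CC)CC)C(C)C | intermediate
13 | (3R,3aR,8aR)‑6,8a‑dimethyl‑3‑(propan‑2‑yl)‑3‑[(triethylsilyl)oxy]‑2,3,3a,5,8,8a‑hexahydroazulen‑4(1H)‑one | CC1=CC[C@@]2(C)CC[C@@](O[Si](CC)(CC)CC)(C(C)C)[C@@H]2C(=O)C1 | intermediate
14 | (3R,3aR,8aR)‑3‑hydroxy‑6,8a‑dimethyl‑3‑(propan‑2‑yl)‑2,3,3a,5,8,8a‑hexahydroazulen‑4(1H)‑one | CC1=CC[C@@]2(C)CC[C@@](O)(C(C)C)[C@@H]2C(=O)C1 | intermediate
15 | (3R,3aS,4S,8aR)‑6,8a‑dimethyl‑3‑(propan‑2‑yl)‑1,2,3,3a,4,5,8,8a‑octahydroazulene‑3,4‑diol | CC1=CC[C@@]2(C)CC[C@@](O)(C(C)C)[C@@H]2[C@@H](O)C1 | intermediate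
16 | 2‑(acetyloxy)benzoyl chloride | CC(=O)Oc1ccccc1C(Cl)=O | starting material
17 | 2‑(acetyloxy)benzoate of 15 at the C6 oxygen | CC1=CC[C@@]2(C)CC[C@@](O)(C(C)C)[C@@H]2[C@@H](OC(=O)c2ccccc2OC(C)=O)C1 | intermediate
18 | (3R,3aS,4S,8aR)‑3‑hydroxy‑6,8a‑dimethyl‑3‑(propan‑2‑yl)‑1,2,3,3a,4,5,8,8a‑octahydroazulen‑4‑yl 2‑hydroxybenzoate | CC1=CC[C@@]2(C)CC[C@@](O)(C(C)C)[C@@H]2[C@@H](OC(=O)c2ccccc2O)C1 | target

## Step count and least certain steps

Total: 13 steps. Longest linear sequence: 13 steps from 1 (8 and 16 are bought).

**Step 7 (key step).** The most likely failure is poor facial selectivity. The two groups on C4 are of similar size close to C5, and the preference for the β face depends on the silyl group lying under ring A; photoenolisation through the C1 methyl could also lower the efficiency. The fallback adds a second control element and sets out from 10. The C8 hydroxyl is silylated (TMSOTf, 2,6‑lutidine) to the C8 trimethylsilyl ether of 10 F1, which is irradiated as in step 7 to the C8 trimethylsilyl ether of the photoadduct F2. Mild methanolysis (PPTS, MeOH) removes the tertiary trimethylsilyl group selectively and returns to 11. A bulky C8 silyloxy group should insist on the convex side of the bicyclo[3.2.0]heptanone, which in the (8R) series corresponds to the β‑face adduct (matched double stereodifferentiation). Both C8 epimers are available from step 6, so the matched pair can be found by experiment.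

**Step 9.** The most likely failure is cleavage of the exocyclic C9–C10 bond, because the C8 radical and the C6 carbonyl both lie in the five‑membered ring that contains C5–C9 and overlap poorly with it; quenching of the resulting primary radical would give a spiro ketone. Hydrogen delivery to the α face of C5 is a second risk, and it cannot be repaired by base because the β,γ‑alkene would move into conjugation. The fallback replaces the hydrogen‑transfer chain by a radical–polar crossover and sets out from 12. Hydrolysis with one equivalent of CsOH·H2O (THF/H2O, 0 °C) gives the cesium oxalate of 11 F3. Irradiation with blue light and [Ir(dF(CF3)ppy)2(dtbbpy)]PF6 (catalytic) in DME/DMF with water oxidises the oxalate, which loses two molecules of CO2 to the C8 radical. No hydrogen‑atom donor is present, so a primary radical can only re‑close, while the electrophilic α‑keto radical at C5 is reduced by the photocatalyst to the C5=C6 enolate and protonated, returning to 13. The regiodefined enolate gives a second handle on C5 through the choice of proton source.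

**Step 8.** The most likely failure is base‑induced loss of the new oxalate from the β‑acyloxy ketone (acidic C7 hydrogens), or retro‑aldol cleavage, during acylation with amine bases. The fallback moves the acylation to the aldol stage and sets out from 9 and 8. After the addition at −78 °C the lithium alkoxide is acylated in the same flask with methyl chlorooxoacetate to the methyl oxalate of 10 F4. Irradiation as in step 7 then returns directly to 12, which is taken into step 9 without contact with base.

**Step 6.** The most likely failure is conjugate addition to 8, or its oligomerisation, and reversal of the aldol on warming; C8 is not controlled either. The fallback uses an ynone that cannot react in these ways and sets out from 9. Addition to 4‑(trimethylsilyl)but‑3‑yn‑2‑one at −78 °C gives the silylalkynyl carbinol F5. Buffered fluoride (TBAF, AcOH, THF, 0 °C) gives the terminal alkynyl carbinol F6. Semi‑hydrogenation (H2, Pd/CaCO3 poisoned with Pb(OAc)2, quinoline) returns to 10; the tetrasubstituted enone alkene is not reduced.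

**Step 11.** The most likely failure is slow exchange of the very hindered tertiary hydroxyl onto boron, so that delivery does not take place or an undirected path gives the C6 epimer. The fallback sets C6 by inversion and sets out from 14. Reduction with NaBH4 and CeCl3·7H2O (MeOH, −78 °C) is expected to come from the β face, away from the angular methyl and the C4 hydroxyl, and to give the 6‑epi diol F7. A Mitsunobu esterification with 2‑hydroxybenzoic acid (PPh3, diisopropyl azodicarboxylate, THF) inverts C6 and returns at 18, without steps 12 and 13.

## Further compounds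

F1 | step 7 | C8 trimethylsilyl ether of 10 | C=C[C@](C)(O[Si](C)(C)C)CC(=O)C1=C(C)CC[C@@]1(O[Si](CC)(CC)CC)C(C)C
F2 | step 7 | C8 trimethylsilyl ether of photoadduct 11 | C[C@@]1(O[Si](C)(C)C)CC(=O)[C@]23[C@H]1C[C@@]2(C)CC[C@@]3(O[Si](CC)(CC)CC)C(C)C
F3 | step 9 | cesium oxalate of 11 | C[C@@]1(OC(=O)C(=O)[O-])CC(=O)[C@]23[C@H]1C[C@@]2(C)CC[C@@]3(O[Si](CC)(CC)CC)C(C)C.[Cs+]
F4 | step 8 | methyl oxalate of 10 | C=C[C@](C)(OC(=O)C(=O)OC)CC(=O)C1=C(C)CC[C@@]1(O[Si](CC)(CC)CC)C(C)C
F5 | step 6 | (3R)‑3‑hydroxy‑3‑methyl‑5‑(trimethylsilyl)pent‑4‑ynoyl analogue of 10 | C[Si](C)(C)C#C[C@](C)(O)CC(=O)C1=C(C)CC[C@@]1(O[Si](CC)(CC)CC)C(C)C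
F6 | step 6 | (3R)‑3‑hydroxy‑3‑methylpent‑4‑ynoyl analogue of 10 | C#C[C@](C)(O)CC(=O)C1=C(C)CC[C@@]1(O[Si](CC)(CC)CC)C(C)C
F7 | step 11 | C6 epimer of diol 15 | CC1=CC[C@@]2(C)CC[C@@](O)(C(C)C)[C@@H]2[C@H](O)C1
A1 | alternative 1 | cyclopropane‑fused diol (C15 bridging C1 and C5 on the hydroxyl face) | CC1=CC[C@]23C[C@@]2([C@H](O)C1)[C@](O)(C(C)C)CC3
A2 | alternative 1 | bicyclic dienediol with the tetrasubstituted C1=C5 alkene | CC1=CCC2=C([C@H](O)C1)[C@](O)(C(C)C)CC2
A3 | alternative 2 | C4 triethylsilyl ether of the hydroazulene C6 ketone (identical with 13) | CC1=CC[C@@]2(C)CC[C@@](O[Si](CC)(CC)CC)(C(C)C)[C@@H]2C(=O)C1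
A4 | alternative 2 | 4,6‑dienal with the dienyl group on C1 and the formyl group on C5 | C=C(C)/C=C/[C@@]1(C)CC[C@@](O[Si](CC)(CC)CC)(C(C)C)[C@@H]1C=O
A5 | alternative 3 | oxygen‑bridged hydroazulenone | CC1=CC(=O)[C@]23O[C@H]1C[C@@]2(C)CC[C@@]3(O[Si](CC)(CC)CC)C(C)C
A6 | alternative 3 | 6‑acetoxy‑5‑methylpyran‑3‑one with the alkenyl carbinol chain on C2 (mixture at the two pyranone stereocentres) | CC(=O)OC1OC(C(=O)C=C1C)[C@](O[Si](CC)(CC)CC)(C(C)C)CCC(C)=C
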